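**Retrosynthetic overview**
1. Last step: methanolysis of the C3 acetate of the fully assembled quinone (3-O-acetyl-3-demethylubiquinone-6).
2. Key disconnection: the ring C6–chain C1' bond, made at the quinone oxidation level by BF3-mediated union of 3-acetoxy-2-methoxy-5-methyl-1,4-benzoquinone (C6 as electrophile) with all-E hexaprenyltrimethylstannane (C1' as nucleophile), with re-oxidation in the same flask. This reverses the polarity of aromatic prenylation, where the arene is the nucleophile and the prenyl carbon the electrophile.
3. Enabling feature: C6 is the only unsubstituted carbon of the para-quinone ring (carbonyls at C1 and C4) and is an enone β-carbon. Only an allyl group delivered there can end in an aromatic hydroquinone, so the quinone ring itself is the activating group and neither carbonyl is ever protected.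
4. Quinone: 2,4,5-trimethoxybenzaldehyde → toluene → ortho-metalation/boronate oxidation (places the C3 oxygen) → acetate → oxidative demethylation. Chain: C20 geranylgeranyl sulfone + C10 8-bromogeranyl acetate → desulfonylation → bromide → stannane.
5. Rings: the single carbocycle is bought as a benzene ring; no ring is formed in the route.

Key step: step 13

Assumption: 2,4,5-trimethoxybenzaldehyde, all-E geranylgeraniol and geranyl acetate are taken as commercial. The target has no stereocentre, so stereocontrol means keeping the five trisubstituted alkenes E. Ring positions follow ubiquinone numbering (C1 and C4 carbonyl, C2 methoxy, C3 hydroxy, C5 methyl, C6 chain); chain positions carry primes.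

**Step 1**
Reactants: 1 2,4,5-trimethoxybenzaldehyde
Product: 2 2,4,5-trimethoxytoluene
Conditions: H2 (4 bar), Pd/C (10 wt %), AcOH, 40 °C
Reagents that add atoms: none
Why: Hydrogenolysis of an electron-rich aryl aldehyde (through the benzylic alcohol) over palladium on carbon in acetic acid is a standard route to methoxytoluenes, and no other reducible group is present.

**Step 2**
Reactants: 2 2,4,5-trimethoxytoluene
Product: 5 2,3,6-trimethoxy-5-methylphenol, via 3-lithio-2,4,5-trimethoxytoluene 3 (not isolated), via dimethyl arylboronate 4 (not isolated)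
Conditions: n-BuLi, TMEDA, THF, 0 °C; B(OMe)3, -78 °C → rt; AcOH, 30 % H2O2, 0 °C → rt
Reagents that add atoms: hydrogen peroxide, OO (phenol oxygen of 5); n-butyllithium, [Li]CCCC (lithium of 3 only); trimethyl borate, COB(OC)OC (B(OMe)2 group of 4 only)
Why: Directed ortho-metalation takes the ring C–H flanked by two methoxy groups, the most acidic site, and borylation followed by boronate oxidation (aryl migration from boron to oxygen) places the phenol oxygen on the carbon that becomes C3 of the quinone.

**Step 3**
Reactants: 5 2,3,6-trimethoxy-5-methylphenol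
Product: 6 2,3,6-trimethoxy-5-methylphenyl acetate
Conditions: Ac2O, pyridine, DMAP (cat.), CH2Cl2, rt
Reagents that add atoms: acetic anhydride, CC(=O)OC(C)=O
Why: DMAP-catalysed O-acylation of a phenol; the acetate takes this oxygen out of the redox chemistry of the next step and is the only protecting group of the route.

**Step 4**
Reactants: 6 2,3,6-trimethoxy-5-methylphenyl acetate
Product: 7 3-acetoxy-2-methoxy-5-methyl-1,4-benzoquinone
Conditions: (NH4)2Ce(NO3)6 (2.5 equiv), MeCN/H2O, 0 °C
Reagents that add atoms: water, O
Why: Oxidative demethylation of a para-dimethoxyarene to the para-benzoquinone, the reaction type that turns 2,3,4,5-tetramethoxytoluene into 2,3-dimethoxy-5-methylbenzoquinone; the methoxy groups at C3 and C6 of the phenyl acetate are the only para-related pair, which fixes the regiochemistry, and the aryl acetate should survive the short acidic oxidation.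

**Step 5**
Reactants: 8 (2E,6E,10E)-geranylgeraniol
Product: 9 (2E,6E,10E)-geranylgeranyl bromide
Conditions: PBr3, Et2O, -10 °C, dark
Reagents that add atoms: phosphorus tribromide, BrP(Br)Br
Why: SN2 bromination of a primary allylic alcohol with PBr3 at low temperature, a reaction known to leave the 2E geometry of polyprenols intact.

**Step 6**
Reactants: 9 (2E,6E,10E)-geranylgeranyl bromide
Product: 10 (2E,6E,10E)-geranylgeranyl p-tolyl sulfone
Conditions: TolSO2Na, DMF, 0 °C → rt
Reagents that add atoms: sodium p-toluenesulfinate, [Na+].Cc1ccc(cc1)S(=O)[O-]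
Why: S-alkylation of the sulfinate anion by the primary allylic bromide (SN2) gives the allylic sulfone without touching the alkenes.

**Step 7**
Reactants: 11 geranyl acetate
Product: 12 (2E,6E)-8-hydroxy-3,7-dimethylocta-2,6-dien-1-yl acetate
Conditions: SeO2 (cat.), t-BuOOH, salicylic acid (cat.), CH2Cl2, rt
Reagents that add atoms: tert-butyl hydroperoxide, CC(C)(C)OO
Why: SeO2-catalysed allylic oxidation (Riley oxidation: ene reaction, then [2,3]-sigmatropic shift) attacks the electron-rich distal alkene at its E-methyl group and gives the E-allylic alcohol, while the 2,3-alkene is deactivated by the allylic acetate.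

**Step 8**
Reactants: 12 (2E,6E)-8-hydroxy-3,7-dimethylocta-2,6-dien-1-yl acetate
Product: 13 (2E,6E)-8-bromo-3,7-dimethylocta-2,6-dien-1-yl acetate
Conditions: CBr4, PPh3, CH2Cl2, -20 → 0 °C
Reagents that add atoms: carbon tetrabromide, BrC(Br)(Br)Br
Why: The Appel reaction converts the primary allylic alcohol into the bromide under neutral conditions, without allylic transposition and without touching the acetate.

**Step 9**
Reactants: 10 (2E,6E,10E)-geranylgeranyl p-tolyl sulfone; 13 (2E,6E)-8-bromo-3,7-dimethylocta-2,6-dien-1-yl acetate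
Product: 15 (2E,6E,10E,14E,18E)-3,7,11,15,19,23-hexamethyl-9-(p-tolylsulfonyl)tetracosa-2,6,10,14,18,22-hexaen-1-yl acetate (racemic at C9), via lithiated sulfone 14 (not isolated)
Conditions: n-BuLi, THF, -78 °C; then 13, THF/DMPU, -78 → -40 °C
Reagents that add atoms: n-butyllithium, [Li]CCCC (lithium of 14 only)
Why: Alkylation of an α-sulfonyl allyl carbanion with a primary allylic bromide (sulfone-based head-to-tail prenyl coupling); the soft carbanion reacts at its α-carbon by SN2 far faster than it attacks the acetate at -78 °C, every alkene keeps its geometry, and the new sulfone-bearing stereocentre at C9 forms racemic and is erased in step 10.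

**Step 10**
Reactants: 15 (2E,6E,10E,14E,18E)-3,7,11,15,19,23-hexamethyl-9-(p-tolylsulfonyl)tetracosa-2,6,10,14,18,22-hexaen-1-yl acetate
Product: 17 all-E-hexaprenol, via lithium alkoxide of the hydroxy sulfone 16 (not isolated)
Conditions: LiBHEt3 (excess), THF, -78 → 0 °C; then PdCl2(dppp) (5 mol %), 0 °C → rt
Reagents that add atoms: lithium triethylborohydride, [Li+].CC[BH-](CC)CC (lithium of 16 only)
Why: Ester reduction by LiBHEt3 is followed by palladium-catalysed reductive desulfonylation of the allylic sulfone (ionisation to a π-allylpalladium complex and hydride delivery to the less substituted terminus, a Tsuji–Trost-type reduction), a reaction known to keep the position and E geometry of the trisubstituted alkene; cleaving the acetate first leaves C1 as an alkoxide that zerovalent palladium cannot ionise.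

**Step 11**
Reactants: 17 all-E-hexaprenol
Product: 18 all-E-hexaprenyl bromide
Conditions: PBr3, Et2O, -10 °C, dark
Reagents that add atoms: phosphorus tribromide, BrP(Br)Br
Why: SN2 bromination of the primary allylic alcohol as in step 5, with retention of the 2E geometry.

**Step 12**
Reactants: 18 all-E-hexaprenyl bromide
Product: 19 all-E-hexaprenyltrimethylstannane
Conditions: Me3SnLi (from Me3SnCl and Li, THF, 0 °C), THF, -78 → -20 °C
Reagents that add atoms: trimethylstannyllithium, C[Sn](C)(C)[Li] (SnMe3 group of 19); chlorotrimethylstannane, C[Sn](C)(C)Cl (tin source from which the stannyllithium is made in the flask); lithium, [Li] (metal that forms the stannyllithium in the flask, no lithium in 19)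
Why: SN2 displacement of the primary allylic bromide by the stannyl anion gives the primary allylstannane with the 2E geometry retained, the standard entry to polyprenyl trialkylstannanes.

**Step 13**
Reactants: 7 3-acetoxy-2-methoxy-5-methyl-1,4-benzoquinone (2 equiv); 19 all-E-hexaprenyltrimethylstannane
Product: 21 3-O-acetyl-3-demethylubiquinone-6, via hexaprenylhydroquinone monoacetate 20 (not isolated)
Conditions: BF3·OEt2, CH2Cl2, -78 → -50 °C; aqueous work-up; then Ag2O, Et2O, rt
Reagents that add atoms: none
Why: BF3 coordinates the quinone and makes ring carbon C6 (the only unsubstituted ring carbon, α to the C1 carbonyl and β to the C4 carbonyl) the electrophile, while σ(C–Sn) hyperconjugation makes the allyl unit of 19 the nucleophile, a union of reversed polarity relative to aromatic prenylation. The allyl group is transferred to the activated quinone (addition at the C1 carbonyl followed by an acid-promoted sigmatropic shift to C6, or direct conjugate attack at C6; both converge), the dienone enolises to hydroquinone 20 with loss of Me3SnF, and Ag2O returns 20 to the quinone level in the same operation. The closest known reaction type is the Lewis-acid-mediated allylation of quinones such as 2,3-dimethoxy-5-methyl-1,4-benzoquinone with polyprenyl trialkylstannanes, which is known to attach the chain through its tin-bearing carbon and to keep the 2E geometry. No ring is closed and no stereocentre is formed. Site selectivity comes from the substrate: adducts at C2, C3 or C5 cannot aromatise, only C6 carries hydrogen, and the adjacent C1 carbonyl is the more electrophilic one because its β-carbon C3 bears the weakly donating acetoxy group whereas the C4 carbonyl is a deactivated vinylogous ester of the C2 methoxy group. Chemoselectivity over the five isolated trisubstituted alkenes comes from the tin substituent, which raises the nucleophilicity of the allylic alkene alone, and from the low temperature.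

**Step 14**
Reactants: 21 3-O-acetyl-3-demethylubiquinone-6
Product: 22 3-demethylubiquinone-6
Conditions: K2CO3, MeOH, 0 °C, argon; then dilute HCl
Reagents that add atoms: none
Why: Base-mediated transesterification (methanolysis) of the acyloxyquinone, a vinylogous mixed anhydride that should cleave faster than anything else reacts; the hydroxyquinone leaves as its stabilised anion, which resists further nucleophilic attack, and is protonated on work-up.

**Compound list**
1 | 2,4,5-trimethoxybenzaldehyde | COc1cc(C=O)c(OC)cc1OC | starting material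
2 | 2,4,5-trimethoxytoluene | COc1cc(C)c(OC)cc1OC | intermediate
3 | 3-lithio-2,4,5-trimethoxytoluene (lithium between the 2- and 4-methoxy groups) | COc1cc(C)c(OC)c([Li])c1OC | intermediate
4 | dimethyl (2,3,6-trimethoxy-5-methylphenyl)boronate | COc1cc(C)c(OC)c(B(OC)OC)c1OC | intermediate
5 | 2,3,6-trimethoxy-5-methylphenol | COc1cc(C)c(OC)c(O)c1OC | intermediate
6 | 2,3,6-trimethoxy-5-methylphenyl acetate | COc1cc(C)c(OC)c(OC(C)=O)c1OC | intermediate
7 | 3-acetoxy-2-methoxy-5-methyl-1,4-benzoquinone (fumigatin acetate) | COC1=C(OC(C)=O)C(=O)C(C)=CC1=O | intermediate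
8 | (2E,6E,10E)-3,7,11,15-tetramethylhexadeca-2,6,10,14-tetraen-1-ol (geranylgeraniol) | OC/C=C(\C)CC/C=C(\C)CC/C=C(\C)CCC=C(C)C | starting material
9 | (2E,6E,10E)-geranylgeranyl bromide | BrC/C=C(\C)CC/C=C(\C)CC/C=C(\C)CCC=C(C)C | intermediate
10 | (2E,6E,10E)-geranylgeranyl p-tolyl sulfone | Cc1ccc(cc1)S(=O)(=O)C/C=C(\C)CC/C=C(\C)CC/C=C(\C)CCC=C(C)C | intermediate
11 | geranyl acetate, (2E)-3,7-dimethylocta-2,6-dien-1-yl acetate | CC(=O)OC/C=C(\C)CCC=C(C)C | starting material
12 | (2E,6E)-8-hydroxy-3,7-dimethylocta-2,6-dien-1-yl acetate | CC(=O)OC/C=C(\C)CC/C=C(\C)CO | intermediate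
13 | (2E,6E)-8-bromo-3,7-dimethylocta-2,6-dien-1-yl acetate | CC(=O)OC/C=C(\C)CC/C=C(\C)CBr | intermediate
14 | α-lithiated geranylgeranyl p-tolyl sulfone | Cc1ccc(cc1)S(=O)(=O)C([Li])/C=C(\C)CC/C=C(\C)CC/C=C(\C)CCC=C(C)C | intermediate
15 | (2E,6E,10E,14E,18E)-3,7,11,15,19,23-hexamethyl-9-(p-tolylsulfonyl)tetracosa-2,6,10,14,18,22-hexaen-1-yl acetate, racemic at C9 | CC(=O)OC/C=C(\C)CC/C=C(\C)CC(S(=O)(=O)c1ccc(C)cc1)/C=C(\C)CC/C=C(\C)CC/C=C(\C)CCC=C(C)C | intermediate
16 | lithium alkoxide of the C30 hydroxy sulfone (15 without its acetyl group) | [Li]OC/C=C(\C)CC/C=C(\C)CC(S(=O)(=O)c1ccc(C)cc1)/C=C(\C)CC/C=C(\C)CC/C=C(\C)CCC=C(C)C | intermediate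
17 | (2E,6E,10E,14E,18E)-3,7,11,15,19,23-hexamethyltetracosa-2,6,10,14,18,22-hexaen-1-ol (all-E-hexaprenol) | OC/C=C(\C)CC/C=C(\C)CC/C=C(\C)CC/C=C(\C)CC/C=C(\C)CCC=C(C)C | intermediate
18 | all-E-hexaprenyl bromide | BrC/C=C(\C)CC/C=C(\C)CC/C=C(\C)CC/C=C(\C)CC/C=C(\C)CCC=C(C)C | intermediate
19 | trimethyl[(2E,6E,10E,14E,18E)-3,7,11,15,19,23-hexamethyltetracosa-2,6,10,14,18,22-hexaen-1-yl]stannane | C[Sn](C)(C)C/C=C(\C)CC/C=C(\C)CC/C=C(\C)CC/C=C(\C)CC/C=C(\C)CCC=C(C)C | intermediate
20 | 3-acetoxy-6-(all-E-hexaprenyl)-2-methoxy-5-methylbenzene-1,4-diol | COc1c(OC(C)=O)c(O)c(C)c(C/C=C(\C)CC/C=C(\C)CC/C=C(\C)CC/C=C(\C)CC/C=C(\C)CCC=C(C)C)c1O | intermediate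
21 | 3-acetoxy-6-(all-E-hexaprenyl)-2-methoxy-5-methyl-1,4-benzoquinone (3-O-acetyl-3-demethylubiquinone-6) | COC1=C(OC(C)=O)C(=O)C(C)=C(C/C=C(\C)CC/C=C(\C)CC/C=C(\C)CC/C=C(\C)CC/C=C(\C)CCC=C(C)C)C1=O | intermediate
22 | 3-hydroxy-6-[(2E,6E,10E,14E,18E)-hexaprenyl]-2-methoxy-5-methyl-1,4-benzoquinone (3-demethylubiquinone-6) | COC1=C(O)C(=O)C(C)=C(C/C=C(\C)CC/C=C(\C)CC/C=C(\C)CC/C=C(\C)CC/C=C(\C)CCC=C(C)C)C1=O | target

**Totals**
Total step count: 14.
Longest linear sequence: 8 steps (steps 5, 6, 9, 10, 11, 12, 13, 14, from geranylgeraniol).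

**Steps most likely to fail**

Step 13 (key step). What may go wrong: delivery of the allyl group through its tertiary terminus or with rotation about C2'–C3' (loss of 2'E purity), protodestannylation of 19 by adventitious acid, Lewis-acid-induced cyclisation of the polyene, or loss of the acetyl group from 7. The fallback uses normal polarity (ring carbon as nucleophile, C1' as electrophile); it sets out from phenol 5 and comes back to the route at 21. Bromination of 5 with NBS (MeCN, 0 °C) at the only free ring position should give 4-bromo-2,3,6-trimethoxy-5-methylphenol F1. Silylation (TBSCl, imidazole, DMF) gives its tert-butyldimethylsilyl ether F2. Bromine–lithium exchange (n-BuLi, THF, -78 °C) gives the aryllithium F3 (not isolated), which is alkylated with bromide 18 in the presence of catalytic CuBr·SMe2 (SN2 at the primary allylic carbon, known to keep the E geometry) to give the hexaprenylated silyl ether F4. Bu4NF (THF, 0 °C) gives the hexaprenylphenol F5, Ac2O/pyridine gives the hexaprenylaryl acetate F6, and (NH4)2Ce(NO3)6 in MeCN/H2O oxidises the para-dimethoxy pair to quinone 21. Step 14 then follows unchanged.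

Step 10. What may go wrong: migration of the C10=C11 double bond or loss of its E geometry when hydride is delivered to the π-allylpalladium intermediate, and hydrogenolysis of the allylic C1 oxygen if acetate cleavage is incomplete before the palladium catalyst is added. The fallback sets out from 15 and comes back at 17. Methanolysis (K2CO3, MeOH, 0 °C) gives the hydroxy sulfone F7. Dissolving-metal reductive desulfonylation (Li, EtNH2, -78 °C) then cleaves the C–S bond by electron transfer; it needs no palladium and cannot ionise the C1–O bond of the alkoxide.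

Step 4. What may go wrong: oxidation across the adjacent methoxy pair to an ortho-quinone, oxidation at the benzylic methyl group, or hydrolytic loss of the acetyl group from the acyloxyquinone in the acidic aqueous medium. The fallback sets out from 2 and comes back at 7. Oxidation of 2 with (NH4)2Ce(NO3)6 gives 2-methoxy-5-methyl-1,4-benzoquinone F8. Thiele–Winter acetoxylation (Ac2O, cat. H2SO4) is expected to place the third oxygen on the ring carbon between the methoxy-bearing carbon and the carbonyl, giving 3-methoxy-6-methylbenzene-1,2,4-triyl triacetate F9; this regiochemistry is less certain than that of the ortho-metalation, which is why it is not the main route. Methanolysis under air (K2CO3, MeOH, O2; then dilute HCl) passes through 3-methoxy-6-methylbenzene-1,2,4-triol F10 (not isolated), which autoxidises to fumigatin F11. Ac2O/pyridine then gives 7.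

**Further compounds**
F1 | step 13 | 4-bromo-2,3,6-trimethoxy-5-methylphenol | COc1c(Br)c(C)c(OC)c(O)c1OC
F2 | step 13 | (4-bromo-2,3,6-trimethoxy-5-methylphenoxy)(tert-butyl)dimethylsilane | COc1c(Br)c(C)c(OC)c(O[Si](C)(C)C(C)(C)C)c1OC
F3 | step 13 | 4-(tert-butyldimethylsilyloxy)-2,3,5-trimethoxy-6-methylphenyllithium | COc1c([Li])c(C)c(OC)c(O[Si](C)(C)C(C)(C)C)c1OC
F4 | step 13 | tert-butyl[4-(all-E-hexaprenyl)-2,3,6-trimethoxy-5-methylphenoxy]dimethylsilane | COc1c(C/C=C(\C)CC/C=C(\C)CC/C=C(\C)CC/C=C(\C)CC/C=C(\C)CCC=C(C)C)c(C)c(OC)c(O[Si](C)(C)C(C)(C)C)c1OC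
F5 | step 13 | 4-(all-E-hexaprenyl)-2,3,6-trimethoxy-5-methylphenol | COc1c(C/C=C(\C)CC/C=C(\C)CC/C=C(\C)CC/C=C(\C)CC/C=C(\C)CCC=C(C)C)c(C)c(OC)c(O)c1OC
F6 | step 13 | 4-(all-E-hexaprenyl)-2,3,6-trimethoxy-5-methylphenyl acetate | COc1c(C/C=C(\C)CC/C=C(\C)CC/C=C(\C)CC/C=C(\C)CC/C=C(\C)CCC=C(C)C)c(C)c(OC)c(OC(C)=O)c1OC
F7 | step 10 | (2E,6E,10E,14E,18E)-3,7,11,15,19,23-hexamethyl-9-(p-tolylsulfonyl)tetracosa-2,6,10,14,18,22-hexaen-1-ol, racemic at C9 | OC/C=C(\C)CC/C=C(\C)CC(S(=O)(=O)c1ccc(C)cc1)/C=C(\C)CC/C=C(\C)CC/C=C(\C)CCC=C(C)C
F8 | step 4 | 2-methoxy-5-methyl-1,4-benzoquinone | COC1=CC(=O)C(C)=CC1=O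
F9 | step 4 | 3-methoxy-6-methylbenzene-1,2,4-triyl triacetate | COc1c(OC(C)=O)cc(C)c(OC(C)=O)c1OC(C)=O
F10 | step 4 | 3-methoxy-6-methylbenzene-1,2,4-triol | COc1c(O)cc(C)c(O)c1O
F11 | step 4 | 3-hydroxy-2-methoxy-5-methyl-1,4-benzoquinone (fumigatin) | COC1=C(O)C(=O)C(C)=CC1=O
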